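All runs were computed on assumed constants; noise was put on by code.

At 160 min the grey flask reads 0.0812 M of product and climbs slowly. You ask for a quick number for the same charge at 640 min. Your hunch is that so long a wait takes the violet flask to the end of the partner, the limiting reagent by charge.

all flasks: free catalyst 0.00100 M
- grey: starting material 0.200 M; partner 0.160 M
- green: starting material 0.0800 M; partner 0.0400 M
- red: starting material 0.100 M; partner 0.160 M
- amber: starting material 0.200 M; partner 0.160 M; product 0.100 M
- violet: starting material 0.200 M; partner 0.160 M; time 640 min

| run | time / min | [product] / M |
|---|---|---|
| grey run | 32 | 0.0403 |
| grey run | 64 | 0.0624 |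
| grey run | 96 | 0.0733 |
| grey run | 130 | 0.0790 |
| grey run | 160 | 0.0812 |
| green run | 32 | 0.0069 |
| green run | 64 | 0.0090 |
| green run | 96 | 0.0116 |
| green run | 130 | 0.0130 |
| green run | 160 | 0.0134 |
| red run | 32 | 0.0253 |
| red run | 64 | 0.0387 |
| red run | 96 | 0.0424 |
| red run | 130 | 0.0449 |
| red run | 160 | 0.0450 |
| amber run | 32 | 0.1415 |
| amber run | 64 | 0.1601 |
| amber run | 96 | 0.1733 |
| amber run | 130 | 0.1801 |
| amber run | 160 | 0.1819 |

(standard deviation of a reading: 6 × 10⁻⁴ M)

- the power of [starting material] that the first rate follows, about the charge of the grey run; measure it at two percent of starting material made into product (one fixed amount of product, the same in the runs compared)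
- the power of [partner] that the first rate follows, about the charge of the grey run; measure it at two percent of starting material made into product
- product in the violet run at 640 min, as a share of the starting material charged

- Overall: starting material + partner -> product, with free catalyst as catalyst.
- Constant volume, constant temperature.
- What is held in complexes is read along with the free species.
- An order is taken over about fifteen percent of the charge, up and down.

I doubt the hunch. Grey's partner charge minus its product is still 0.0788 M, so the flattening is not an empty partner. Added product doesn't explain it either: amber, charged with 0.100 M of product, has gained 0.0819 M at 160 min, about what grey has made.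

So I read the fade itself. Over two equal intervals ending at 96 min, grey gains 0.0221 M and then 0.0109 M, about half. I call the natural log of the ratio of two successive gains, divided by the interval, the fading constant, here 0.0221 min⁻¹. If each gain keeps that ratio to the last, product climbs towards a ceiling. At 160 min grey then stands short of its ceiling by the fraction 2.92%, which puts the ceiling at 0.0836 M. Violet has grey's charge, so I commit to 41.8% of the starting material charged, not the 80.0% your hunch needs.

The forecast says 41.7%, with a range of 40.8% to 43%, and my figure stands close to it. It gives orders of 0.6 in starting material and 0.9 in partner. It says grey's fade “points to catalyst death”. I leave the cause open, since my number doesn't use one.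

Violet gives 41.7% at 640 min, and the orders are 0.67 in starting material and 1.0 in partner, the second above the forecast's. The flask runs on these steps:

    2 free catalyst ⇌ catalyst dimer, settled at all times (5000 M⁻¹)
    catalyst dimer + starting material + partner → product + catalyst dimer (340.2 M⁻² min⁻¹)
    2 starting material ⇌ idle substrate dimer, settled at all times (7.200 M⁻¹)
    starting material → decomposed substrate (0.01962 min⁻¹)

Violet's product stays low because starting material decomposes: the violet run gives 41.7% with that step and 77.5% without it. Grey's fading constant and ceiling, carried to amber, put the product made at a quarter of the starting material charged at 41.2 min, and the amber flask gets there later, at 43.8 min.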